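**Strategy.** Ring A of the target (labdane numbering) is read as the adduct of an intramolecular Diels–Alder reaction. A C3=C4 enoate retron turns C2–C3–C4–C5 into a 2-methoxycarbonyl diene and C10–C1 into an isopropenyl dienophile, joined by the C6–C9 chain of ring B. One thermal step closes rings A and B and sets C5 and the quaternary C10 from the single auxiliary-derived stereocentre C9; the C19 ester on C4 doubles as steric director for trans fusion. The precursor is an open-chain hexaene ester that already carries the complete (E)-dienyl side chain. Reductive methylation at C4, allylic hydroxylation at C7, ester cleavage and acetylation finish the synthesis.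

Key step: step 10

Remark: atoms carry labdane numbers (decalin C1–C10; C18 methyl and C19 carboxyl on C4; C20 methyl on C10; C17 methylene on C8; side chain C11–C16). The SMILES is read as the 7α (7R) acetate, and 1, 4, 5 and 11 are taken as purchasable.

Step 1
Reactants: 1 (2E)-3-methylpent-2-en-4-yn-1-ol
Product: 2 (2E)-3-methylpenta-2,4-dien-1-ol
Conditions: H2 (1 atm), Pd/CaCO3 poisoned with Pb(OAc)2, quinoline, EtOAc, 0 °C
Reagents that add atoms: none
Why: Semi-hydrogenation of the terminal alkyne over lead-poisoned palladium should stop at the vinyl group and leave the defined (E)-trisubstituted alkene untouched, which fixes the side-chain geometry for the whole route.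

Step 2
Reactants: 2 (2E)-3-methylpenta-2,4-dien-1-ol
Product: 3 (3E)-5-bromo-3-methylpenta-1,3-diene
Conditions: PBr3, Et2O, −20 → 0 °C; used crude
Reagents that add atoms: phosphorus tribromide BrP(Br)Br
Why: Bromination of the primary allylic alcohol through its phosphite ester (SN2 displacement by bromide) should give the primary dienyl bromide with the (E)-geometry retained, the tertiary allylic isomer being disfavoured.

Step 3
Reactants: 4 (4R)-4-benzyl-1,3-oxazolidin-2-one; 5 3-methylbut-2-enoyl chloride
Product: 7 (4R)-4-benzyl-3-(3-methylbut-2-enoyl)-1,3-oxazolidin-2-one, via N-lithio oxazolidinone 6 (not isolated)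
Conditions: n-BuLi, THF, −78 °C; then 5, −78 → 0 °C
Reagents that add atoms: none
Why: N-Acylation of the lithiated oxazolidinone by the acid chloride is the standard attachment of an Evans auxiliary and sets no stereocentre.

Step 4
Reactants: 7 (4R)-4-benzyl-3-(3-methylbut-2-enoyl)-1,3-oxazolidin-2-one; 3 (3E)-5-bromo-3-methylpenta-1,3-diene
Product: 9 (4R)-4-benzyl-3-[(2R,4E)-5-methyl-2-(prop-1-en-2-yl)hepta-4,6-dienoyl]-1,3-oxazolidin-2-one, via sodium dienolate 8 (not isolated)
Conditions: NaN(SiMe3)2, THF, −78 °C; then 3, −78 → −40 °C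
Reagents that add atoms: none
Why: Evans asymmetric alkylation in its deconjugative form: γ-deprotonation gives the chelated (Z)-dienolate, which the allylic bromide should alkylate at the α-carbon on the face opposite the benzyl group, setting C9 as (R) and creating the isopropenyl group in the same event.

Step 5
Reactants: 9 (4R)-4-benzyl-3-[(2R,4E)-5-methyl-2-(prop-1-en-2-yl)hepta-4,6-dienoyl]-1,3-oxazolidin-2-one
Product: 10 (2R,4E)-N-methoxy-N,5-dimethyl-2-(prop-1-en-2-yl)hepta-4,6-dienamide
Conditions: AlMe3, MeNH(OMe)·HCl, CH2Cl2, 0 → 25 °C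
Reagents that add atoms: N,O-dimethylhydroxylamine hydrochloride CNOC.Cl
Why: Aluminium-amide transamidation of the imide (Weinreb amide formation) cleaves the auxiliary at the exocyclic carbonyl under non-basic conditions, so the α-stereocentre C9 should survive.

Step 6
Reactants: 10 (2R,4E)-N-methoxy-N,5-dimethyl-2-(prop-1-en-2-yl)hepta-4,6-dienamide; 11 (4-bromobut-1-yn-1-yl)trimethylsilane
Product: 13 (6R,8E)-9-methyl-6-(prop-1-en-2-yl)-1-(trimethylsilyl)undeca-8,10-dien-1-yn-5-one, via Grignard reagent 12 (not isolated)
Conditions: 11, Mg, THF, 25 °C; then 10, THF, −20 → 0 °C; aq. NH4Cl, 0 °C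
Reagents that add atoms: none
Why: Weinreb ketone synthesis: the chelated tetrahedral adduct stops the Grignard addition at the ketone stage and releases the ketone only on cold, mildly acidic quench, which limits enolisation of the β,γ-unsaturated α-stereocentre C9.

Step 7
Reactants: 13 (6R,8E)-9-methyl-6-(prop-1-en-2-yl)-1-(trimethylsilyl)undeca-8,10-dien-1-yn-5-one
Product: 14 trimethyl[(6R,8E)-9-methyl-5-methylidene-6-(prop-1-en-2-yl)undeca-8,10-dien-1-yn-1-yl]silane
Conditions: Zn, CH2Br2, TiCl4, THF/CH2Cl2, 0 → 25 °C
Reagents that add atoms: dibromomethane BrCBr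
Why: Takai–Lombardo methylenation with the non-basic zinc/titanium methylene reagent converts enolisable ketones into 1,1-disubstituted alkenes without epimerisation or double-bond migration, which installs the C8=C17 methylene while keeping C9 intact.

Step 8
Reactants: 14 trimethyl[(6R,8E)-9-methyl-5-methylidene-6-(prop-1-en-2-yl)undeca-8,10-dien-1-yn-1-yl]silane
Product: 16 methyl (7R,9E)-10-methyl-6-methylidene-7-(prop-1-en-2-yl)dodeca-9,11-dien-2-ynoate, via lithium acetylide 15 (not isolated)
Conditions: MeLi·LiBr, THF, 0 → 25 °C; then ClCO2Me, −78 °C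
Reagents that add atoms: methyl chloroformate COC(=O)Cl
Why: Nucleophilic desilylation of the alkynylsilane by methyllithium gives the lithium acetylide directly, and its C-acylation by the chloroformate should give the alk-2-ynoate that carries the future C19 ester.

Step 9
Reactants: 16 methyl (7R,9E)-10-methyl-6-methylidene-7-(prop-1-en-2-yl)dodeca-9,11-dien-2-ynoate
Product: 18 methyl (2Z,7R,9E)-2-ethenyl-10-methyl-6-methylidene-7-(prop-1-en-2-yl)dodeca-2,9,11-trienoate, via vinylstannane 17 (not isolated)
Conditions: Bu3SnH, Pd(PPh3)4 (cat.), THF, 0 °C; then vinyl bromide, CuI, CsF, DMF, 45 °C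
Reagents that add atoms: vinyl bromide C=CBr
Why: Palladium-catalysed syn-hydrostannation of the ynoate places tin on the α-carbon, and Stille coupling with retention then puts the vinyl group there, so the chain ends up cis to the ester ((Z)-enoate) and trans to the new vinyl group, the diene geometry the cycloaddition needs.

Step 10
Reactants: 18 methyl (2Z,7R,9E)-2-ethenyl-10-methyl-6-methylidene-7-(prop-1-en-2-yl)dodeca-2,9,11-trienoate
Product: 19 methyl (4aR,5S,8aR)-4a-methyl-6-methylidene-5-[(2E)-3-methylpenta-2,4-dien-1-yl]-3,4,4a,5,6,7,8,8a-octahydronaphthalene-1-carboxylate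
Conditions: PhMe (0.005 M), BHT (cat.), sealed tube, 170 °C
Reagents that add atoms: none
Why: Thermal intramolecular Diels–Alder reaction of the deca-1,7,9-triene unit: the diene C2=C3–C4=C5 and the isopropenyl dienophile C10=C1 combine suprafacially in one concerted [4+2] step, forming C1–C2 and C5–C10. The closest known reaction type is the fused-mode (type 1) cycloaddition of unactivated 1,7,9-decatrienes to trans-octalins bearing an angular methyl group. Ring B closes at C5–C10 through the six-membered chair-like tether C6–C9 with both π-systems exocyclic to it, and ring A closes as the cyclohexene of the cycloaddition (C1–C2 bond, new C3=C4 enoate). C5 and C10 are set by C9: its dienylmethyl group should sit equatorial in the chair tether, so the diene adds to the dienophile face that puts H9 anti to the C10 methyl, while the C4 ester, cis to the tether, clashes with the C6/C7 hydrogens in the cis-fused transition state and so directs the trans ring fusion. The step needs periselectivity and geometric integrity: the side-chain diene and the C8 methylene reach the reacting partners only through two-atom tethers and should stay out, the (Z)-enoate holds the tether on the outside position of the diene, and Cope drift of the 1,5-diene units is uphill because it would break the side-chain conjugation and build a quaternary C13.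

Step 11
Reactants: 19 methyl (4aR,5S,8aR)-4a-methyl-6-methylidene-5-[(2E)-3-methylpenta-2,4-dien-1-yl]-3,4,4a,5,6,7,8,8a-octahydronaphthalene-1-carboxylate
Product: 21 methyl (1S,4aR,5S,8aR)-1,4a-dimethyl-6-methylidene-5-[(2E)-3-methylpenta-2,4-dien-1-yl]decahydronaphthalene-1-carboxylate, via lithium ester enolate 20 (not isolated)
Conditions: LiBH(s-Bu)3, THF, −78 °C; then MeI, HMPA, −78 → 0 °C
Reagents that add atoms: iodomethane CI
Why: Reductive alkylation: conjugate hydride addition to the enoate at C3 gives the exocyclic ester enolate, and methyl iodide should attack C4 from the α-face, away from the axial C10 methyl, to give the equatorial 4α-methyl and the axial 4β (C19) ester, (1S).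

Step 12
Reactants: 21 methyl (1S,4aR,5S,8aR)-1,4a-dimethyl-6-methylidene-5-[(2E)-3-methylpenta-2,4-dien-1-yl]decahydronaphthalene-1-carboxylate
Product: 22 methyl (1S,4aR,5R,7R,8aR)-7-hydroxy-1,4a-dimethyl-6-methylidene-5-[(2E)-3-methylpenta-2,4-dien-1-yl]decahydronaphthalene-1-carboxylate
Conditions: SeO2 (0.5 equiv), t-BuOOH, CH2Cl2, 0 → 25 °C
Reagents that add atoms: selenium dioxide O=[Se]=O; tert-butyl hydroperoxide CC(C)(C)OO
Why: Selenium dioxide allylic oxidation (ene reaction followed by [2,3]-sigmatropic shift) of the exocyclic C8=C17 alkene should take hydrogen from the C7 methylene rather than the hindered tertiary C9–H and deliver oxygen axially on the α-face, giving the 7α (7R) alcohol with the alkene restored at C8=C17, while the conjugated side-chain diene is expected to react more slowly.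

Step 13
Reactants: 22 methyl (1S,4aR,5R,7R,8aR)-7-hydroxy-1,4a-dimethyl-6-methylidene-5-[(2E)-3-methylpenta-2,4-dien-1-yl]decahydronaphthalene-1-carboxylate
Product: 23 (1S,4aR,5R,7R,8aR)-7-hydroxy-1,4a-dimethyl-6-methylidene-5-[(2E)-3-methylpenta-2,4-dien-1-yl]decahydronaphthalene-1-carboxylic acid
Conditions: n-PrSH, n-BuLi, HMPA, 25 °C; then aq. HCl
Reagents that add atoms: none
Why: SN2 O-demethylation by the thiolate attacks the ester methyl group and not the carbonyl, so it should cleave the hindered axial C19 methyl ester at room temperature without touching the diene, the allylic alcohol or any stereocentre.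

Step 14
Reactants: 23 (1S,4aR,5R,7R,8aR)-7-hydroxy-1,4a-dimethyl-6-methylidene-5-[(2E)-3-methylpenta-2,4-dien-1-yl]decahydronaphthalene-1-carboxylic acid
Product: 24 (1S,4aR,5R,7R,8aR)-7-acetoxy-1,4a-dimethyl-6-methylidene-5-[(2E)-3-methylpenta-2,4-dien-1-yl]decahydronaphthalene-1-carboxylic acid (CNP0135450.1)
Conditions: Ac2O, pyridine, DMAP (cat.), CH2Cl2, 25 °C; then aq. NaHCO3, then dilute HCl
Reagents that add atoms: acetic anhydride CC(=O)OC(C)=O
Why: Nucleophile-catalysed acetylation of the axial 7α-alcohol proceeds with retention at C7, and any mixed anhydride of the hindered tertiary acid is hydrolysed on aqueous work-up, which frees the C19 acid.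

**Compound list**

1 | (2E)-3-methylpent-2-en-4-yn-1-ol | C#C/C(C)=C/CO | starting material
2 | (2E)-3-methylpenta-2,4-dien-1-ol | C=C/C(C)=C/CO | intermediate
3 | (3E)-5-bromo-3-methylpenta-1,3-diene | C=C/C(C)=C/CBr | intermediate
4 | (4R)-4-benzyl-1,3-oxazolidin-2-one | O=C1N[C@H](Cc2ccccc2)CO1 | starting material
5 | 3-methylbut-2-enoyl chloride | CC(C)=CC(=O)Cl | starting material
6 | N-lithio-(4R)-4-benzyl-1,3-oxazolidin-2-one | [Li]N1C(=O)OC[C@H]1Cc1ccccc1 | intermediate
7 | (4R)-4-benzyl-3-(3-methylbut-2-enoyl)-1,3-oxazolidin-2-one | CC(C)=CC(=O)N1[C@H](Cc2ccccc2)COC1=O | intermediate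
8 | sodium (1Z)-1-[(4R)-4-benzyl-2-oxo-1,3-oxazolidin-3-yl]-3-methylbuta-1,3-dien-1-olate (dienolate of 7) | [Na+].[O-]/C(=C\C(C)=C)N1[C@H](Cc2ccccc2)COC1=O | intermediate
9 | (4R)-4-benzyl-3-[(2R,4E)-5-methyl-2-(prop-1-en-2-yl)hepta-4,6-dienoyl]-1,3-oxazolidin-2-one | C=C/C(C)=C/C[C@@H](C(=O)N1[C@H](Cc2ccccc2)COC1=O)C(C)=C | intermediate
10 | (2R,4E)-N-methoxy-N,5-dimethyl-2-(prop-1-en-2-yl)hepta-4,6-dienamide | C=C/C(C)=C/C[C@@H](C(=O)N(C)OC)C(C)=C | intermediate
11 | (4-bromobut-1-yn-1-yl)trimethylsilane | C[Si](C)(C)C#CCCBr | starting material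
12 | [4-(trimethylsilyl)but-3-yn-1-yl]magnesium bromide | C[Si](C)(C)C#CCC[Mg]Br | intermediate
13 | (6R,8E)-9-methyl-6-(prop-1-en-2-yl)-1-(trimethylsilyl)undeca-8,10-dien-1-yn-5-one | C=C/C(C)=C/C[C@@H](C(=O)CCC#C[Si](C)(C)C)C(C)=C | intermediate
14 | trimethyl[(6R,8E)-9-methyl-5-methylidene-6-(prop-1-en-2-yl)undeca-8,10-dien-1-yn-1-yl]silane | C=C/C(C)=C/C[C@@H](C(=C)CCC#C[Si](C)(C)C)C(C)=C | intermediate
15 | [(6R,8E)-9-methyl-5-methylidene-6-(prop-1-en-2-yl)undeca-8,10-dien-1-yn-1-yl]lithium | C=C/C(C)=C/C[C@@H](C(=C)CCC#C[Li])C(C)=C | intermediate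
16 | methyl (7R,9E)-10-methyl-6-methylidene-7-(prop-1-en-2-yl)dodeca-9,11-dien-2-ynoate | C=C/C(C)=C/C[C@@H](C(=C)CCC#CC(=O)OC)C(C)=C | intermediate
17 | methyl (2E,7R,9E)-10-methyl-6-methylidene-7-(prop-1-en-2-yl)-2-(tributylstannyl)dodeca-2,9,11-trienoate | C=C/C(C)=C/C[C@@H](C(=C)CC/C=C(/[Sn](CCCC)(CCCC)CCCC)C(=O)OC)C(C)=C | intermediate
18 | methyl (2Z,7R,9E)-2-ethenyl-10-methyl-6-methylidene-7-(prop-1-en-2-yl)dodeca-2,9,11-trienoate | C=C/C(C)=C/C[C@@H](C(=C)CC/C=C(/C=C)C(=O)OC)C(C)=C | intermediate
19 | methyl (4aR,5S,8aR)-4a-methyl-6-methylidene-5-[(2E)-3-methylpenta-2,4-dien-1-yl]-3,4,4a,5,6,7,8,8a-octahydronaphthalene-1-carboxylate | C=C/C(C)=C/C[C@H]1C(=C)CC[C@@H]2[C@]1(C)CCC=C2C(=O)OC | intermediate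
20 | lithium ester enolate from 1,4-hydride addition to 19 (exocyclic C4=C(OMe)OLi; C5, C9, C10 as in 19) | C=C/C(C)=C/C[C@H]1C(=C)CC[C@@H]2[C@]1(C)CCCC2=C(OC)O[Li] | intermediate
21 | methyl (1S,4aR,5S,8aR)-1,4a-dimethyl-6-methylidene-5-[(2E)-3-methylpenta-2,4-dien-1-yl]decahydronaphthalene-1-carboxylate | C=C/C(C)=C/C[C@H]1C(=C)CC[C@@H]2[C@]1(C)CCC[C@]2(C)C(=O)OC | intermediate
22 | methyl (1S,4aR,5R,7R,8aR)-7-hydroxy-1,4a-dimethyl-6-methylidene-5-[(2E)-3-methylpenta-2,4-dien-1-yl]decahydronaphthalene-1-carboxylate | C=C/C(C)=C/C[C@H]1C(=C)[C@H](O)C[C@@H]2[C@]1(C)CCC[C@]2(C)C(=O)OC | intermediate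
23 | (1S,4aR,5R,7R,8aR)-7-hydroxy-1,4a-dimethyl-6-methylidene-5-[(2E)-3-methylpenta-2,4-dien-1-yl]decahydronaphthalene-1-carboxylic acid | C=C/C(C)=C/C[C@H]1C(=C)[C@H](O)C[C@@H]2[C@]1(C)CCC[C@]2(C)C(=O)O | intermediate
24 | (1S,4aR,5R,7R,8aR)-7-acetoxy-1,4a-dimethyl-6-methylidene-5-[(2E)-3-methylpenta-2,4-dien-1-yl]decahydronaphthalene-1-carboxylic acid | C=C/C(C)=C/C[C@H]1C(=C)[C@H](OC(C)=O)C[C@@H]2[C@]1(C)CCC[C@]2(C)C(=O)O | target

**Step count and risks**

Total step count: 14. Longest linear sequence: 13 steps (steps 1, 2 and 4–14).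

The three steps most likely to fail, in order of risk:

Step 10. The acyclic stereocentre C9 may discriminate the two dienophile faces only moderately, the ring fusion may not be cleanly trans, and at 170 °C sigmatropic drift of the skipped dienes or oligomerisation of the electron-poor diene may compete. The fallback sets out from 18 and returns at 19. The thermal pericyclic mode would be replaced by a metal-templated [4+2] of the same triene with a cationic monovalent rhodium catalyst such as [Rh(cod)2]SbF6 in CH2Cl2 at 25–40 °C. This runs through oxidative cyclisation of diene and alkene to a rhodacycle followed by reductive elimination, a process known for unactivated diene–ene tethers, and it avoids the high temperature. It makes no new compound (F0).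

Step 12. Allylic oxidation may also occur on the side-chain diene (C16 methyl, C11 methylene), and the C7 alcohol may be over-oxidised to the enone. The fallback sets out from 21 and returns at 22. The diene would first be masked: 21 in liquid SO2 (hydroquinone, sealed tube, 25 °C) should undergo cheletropic addition to the sulfolene adduct F1. SeO2/t-BuOOH would then hydroxylate C7 next to the only remaining reactive alkene to give the hydroxy sulfolene F2. Heating F2 (PhMe, NaHCO3, 110 °C) extrudes SO2 stereospecifically and returns the (E)-diene.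

Step 11. Hydride delivery may be incompletely 1,4-selective, and C-methylation of the hindered, borane-associated enolate may be sluggish or poorly face-selective. The fallback sets out from 19 and returns at 21. Reduction and alkylation would be separated: Mg in MeOH should reduce the enoate to the saturated ester F3 (C4 epimers). LiN(i-Pr)2 in THF/HMPA at −78 °C followed by MeI then methylates its free lithium enolate from the α-face.

Further compounds
F0 | step 10 | none | none
F1 | step 12 | sulfolene adduct of 21 (C12–C15 of the side chain closed through SO2 to a 3-methyl-2,5-dihydrothiophene 1,1-dioxide ring, C12 epimers) | CC1=CCS(=O)(=O)C1C[C@H]1C(=C)CC[C@@H]2[C@]1(C)CCC[C@]2(C)C(=O)OC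
F2 | step 12 | 7α-hydroxy derivative of sulfolene adduct F1 | CC1=CCS(=O)(=O)C1C[C@H]1C(=C)[C@H](O)C[C@@H]2[C@]1(C)CCC[C@]2(C)C(=O)OC
F3 | step 11 | 3,4-dihydro derivative of 19, methyl 4a-methyl-6-methylidene-5-[(2E)-3-methylpenta-2,4-dien-1-yl]decahydronaphthalene-1-carboxylate (C4 epimers, other centres as in 19) | C=C/C(C)=C/C[C@H]1C(=C)CC[C@@H]2[C@]1(C)CCCC2C(=O)OC
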